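## Structural features

The target is a (2S)-flavanone. Ring A is a phloroglucinol-type benzene with free hydroxyls at C5 and C7, ring C is the dihydropyranone that holds the single ring stereocentre C2, and ring B is a 4-hydroxy-2-methoxyphenyl group on C2. C8 of ring A carries, through the benzylic methylene C1'', a ten-carbon chain in which the methine C2'' (R, bearing the prenyl methylene C3'') stands next to the methine C7'' (R, bearing a methyl group and the hydroxymethyl carbon C9''). These two are the only contiguous stereocentres, and ring A separates them from C2, so no relay of chirality between chain and ring C can be counted on. The fragile elements are the flavanone (retro-oxa-Michael opening under base erases C2), the trisubstituted alkene C4''=C5'' (no hydrogenation or strong acid once it exists), and the very electron-rich ring A (any leaving group on C1'' ionises). The real difficulties are three: the acyclic vicinal pair C2''/C7''; closure of ring C onto the oxygen at C8a and not onto the similar oxygen at C5 (8-alkyl versus 6-alkyl flavanone); and the C2 centre with its ortho-substituted aryl group. The key step uses the fact that C3''–C2''–C7''–C9'' is a masked trans-3,4-disubstituted γ-butyrolactone, with C3'' as lactone carbonyl and C9'' as ring OCH2. The C7''–CH3 and C1''–C2'' bonds can then both be made on a butenolide, with ring A entering as its aldehyde, whose one ortho oxygen destined to become O1 later decides the 8-alkyl regiochemistry.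

## Logic of the disconnections

24 to 23: the three aryl O–CH2 acetal bonds are cut. The phenols must stay masked through the organometallic steps, and acetal cleavage is the only operation left once C2 exists. The forward step needs acid mild enough to spare C2 and the alkene C4''=C5''.

23 to 17 and 22: the C2–C1' bond is cut. Ring B becomes a simple separate fragment, and C2 is set last, by a chiral catalyst, independent of the remote chain centres. The forward conjugate arylation must discriminate the faces of a deactivated 5,7-dioxygenated chromone with an ortho-substituted aryl donor in a base-free medium.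

22 to 19 to 18: the C–B bond and one O–CH2 bond are cut, which leads to a commercial bromophenol. The forward demand is only that the acetal survives the metalation and the hydrolysis of the borate.

17 to 15 to 14: the O1–C2 bond (oxa-Michael closure via 16) and the C4–C3 bond (acetylide addition) are cut. The chromone is thereby reduced to an ortho-hydroxy aldehyde without any acidic step. The forward demand is that the phenol at C8a is the only free phenol, so that ring C can close in one direction only.

14 to 12: the C4a–C4 bond is cut. A formyl group ortho to the one free phenol is the mildest acyl equivalent that tolerates the alkene and the acetals. Since the other ortho position of that phenol is C8, the forward formylation has only to be ortho-specific.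

12 to 11: the C4''=C5'' double bond is cut. Olefination of a lactol builds the prenyl terminus and releases C9''–OH in one operation, with no protecting group on that alcohol. The forward step needs excess ylide because two acidic hydroxyls are present.

11 to 9 (via 10): the C3''–C4'' bond is cut. C3'', the former lactone carbonyl, must end as a methylene with one more carbon attached, so a one-carbon homologation of the lactol is required. The forward demand is that C2'', α to the aldehyde in the open form of 9, is not epimerised.

9 to 8: an adjustment of oxidation level at C3''. The forward reduction must stop at the lactol.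

8 to 7: the C1''–O bond of the carbinol and the O–CH2Ph bond are cut. Both are benzylic C–O bonds, and one hydrogenolysis, placed before any alkene exists, removes the superfluous carbinol oxygen and uncovers the C8a phenol. The forward demand is that C2'' is not lost through elimination across C1''–C2''.

7 to 3, 4 and 5: the C7''–CH3 and C1''–C2'' bonds are cut. This is the strategic simplification: both chain stereocentres and the link to ring A arise from three simple components. The forward step must set C7'' by catalyst control, set C2'' trans to it by substrate control, and trap the enolate before it decomposes.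

3 to 2 to 1: the O–CH2 bonds of two acetals and one benzyl ether are cut. If all three ring-A oxygens carried the same group, the two oxygens flanking the later acyl carbon could not be told apart, and ring C could close to the 6-alkyl isomer. The aldehyde is therefore built with one ortho oxygen marked as a benzyl ether. The forward differentiation relies on the hydrogen bond between one ortho hydroxyl and the formyl group.

## Other disconnections considered

Alternative 1: The cut dismantles ring A itself, at C8a–C8, C6–C7 and C8a–C4a.
- Forward step: 3-ethoxycyclobut-2-en-1-one A2 would be heated with the side-chain silyloxyalkyne A3. Ring opening of A2, ketene–alkyne [2+2] cycloaddition, a second four-electron ring opening, six-electron electrocyclisation and tautomerisation should give phenol A1.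
- In favour: the three ring-A oxygens are differentiated by the mechanism itself (free OH at C8a, silyl ether at C7, ethyl ether at C5). On this structural point the alternative is better than the chosen plan, which has to engineer the same result through steps 1, 2 and 4. It is also thermal and neutral, tolerates the alkene, and needs no benzylic deoxygenation.
- Against: it sets no stereocentre. C2'' and C7'' would have to be made beforehand on A3, by something like step 3 followed by conversion of a carbonyl group into a sensitive silyloxyalkyne. The ethyl ether at O5 is a poor last protecting group beside the 2'-methoxy group and the alkene. Ring C and C2 remain to be made as in steps 8 to 14.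
- Comparison: mechanistically cleaner for ring A, but longer overall and silent on the stereochemical problem.

Alternative 2: The cut is O1–C8a.
- Forward step: the bromo anti-diol A5 would be treated with Pd(OAc)2 (a divalent palladium precatalyst), a bulky di-tert-butylbiarylphosphine and Cs2CO3. The C2 hydroxyl should couple with the C8a bromide with retention to give flavan-4-ol A4, whose C4 carbinol is then oxidised.
- In favour: C2 would be fixed by carbonyl chemistry before ring closure, and the C–O coupling does not touch it. This avoids the conjugate arylation of a deactivated chromone with an ortho-substituted donor, so on the security of C2 it is arguably better than the chosen plan. The direction of ring closure is fixed by the bromine, equal to the free-phenol device used here.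
- Against: the bromide lies between two ortho substituents on an electron-rich ring, so oxidative addition and C–O reductive elimination are both slow. A secondary benzylic palladium alkoxide can undergo β-hydride elimination. The C4 carbinol on a trioxygenated ring ionises easily. A hexasubstituted brominated ring A must be carried through the side-chain chemistry, and a stereocentre at C4 is made only to be destroyed.
- Comparison: several steps longer, with one extra redox operation.

Alternative 3: The cut is C2–C3.
- Forward step: the diazomethyl ketone A7 would be decomposed by Rh2(PTTL)4, dirhodium tetrakis[N-phthaloyl-tert-leucinate] (divalent rhodium), used as whichever enantiomer delivers the (2S) product. The carbenoid at C3 should insert into one benzylic O–CH2 hydrogen and give flavanone A6.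
- In favour: ring B would arrive by simple O-benzylation of the C8a phenol, the same handle as in the chosen plan. Ring C and C2 would be formed in one step without any boron reagent. On paper the end game is as short as, or shorter than, steps 9 to 13.
- Against: a carbenoid from a diazomethyl ketone is of the least selective class. The closure needs a 1,6-insertion against the usual 1,5 preference. The ether oxygen can attack the carbenoid, and the oxonium ylide would then undergo a [1,2]-benzyl shift that contracts ring C to a five-membered ring. The alkene C4''=C5'' invites cyclopropanation and ring B invites aromatic cycloaddition. The diazoketone would also have to be made from a hindered 2,6-disubstituted aroyl chloride.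
- Comparison: shorter, but with chemoselectivity and enantioselectivity far less predictable than the catalyst-controlled arylation.

Key step: step 3

Assumption: the sense of induction of the two chiral catalysts (steps 3 and 13) is inferred from the closest cyclic-enone analogies; both ligands exist in either antipode, and the antipode meant is the one that gives (4R) in 7 and (2S) in 23.

## Route

Step 1
Reactants: 1 2,4,6-trihydroxybenzaldehyde
Product: 2 2-hydroxy-4,6-bis(methoxymethoxy)benzaldehyde
Conditions: MOMCl (2.2 equiv), i-Pr2NEt (3 equiv), CH2Cl2, 0 °C → rt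
Reagents that add atoms: chloromethyl methyl ether, COCCl
Why: Williamson-type O-alkylation of the two most available phenols. The second ortho hydroxyl is held in a hydrogen bond to the formyl oxygen and should stay free under amine-base conditions, which singles out the future O1.

Step 2
Reactants: 2 2-hydroxy-4,6-bis(methoxymethoxy)benzaldehyde
Product: 3 2-(benzyloxy)-4,6-bis(methoxymethoxy)benzaldehyde
Conditions: BnBr (1.2 equiv), K2CO3, DMF, 50 °C
Reagents that add atoms: benzyl bromide, BrCc1ccccc1
Why: Williamson ether synthesis; carbonate in DMF breaks the chelate and alkylates the remaining phenol. The benzyl group marks the oxygen that becomes O1 and is the one group that step 4 removes.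

Step 3
Reactants: 4 furan-2(5H)-one (1.5 equiv); 5 dimethylzinc (3 equiv); 3 2-(benzyloxy)-4,6-bis(methoxymethoxy)benzaldehyde
Product: 7 (3S,4R)-3-{[2-(benzyloxy)-4,6-bis(methoxymethoxy)phenyl](hydroxy)methyl}-4-methyldihydrofuran-2(3H)-one (both carbinol epimers), via methylzinc enolate 6 (not isolated)
Conditions: Cu(OTf)2 (2 mol %), dipeptide-derived Schiff-base aryl phosphine ligand (5 mol %), toluene, −30 → 0 °C, 3 present from the start; sat. aq. NH4Cl
Reagents that add atoms: none
Why: Dimethylzinc reduces Cu(OTf)2 to a monovalent copper–methyl species on the chiral phosphine, which binds the C=C bond of 4 and transfers methyl to C4 (the future C7'') through a trivalent copper alkyl and reductive elimination, giving zinc enolate 6. The closest known reaction type is the copper-catalysed enantioselective conjugate addition of dialkylzincs to unsaturated lactones run with an aldehyde present as in situ trap. Enolate 6 then adds to aldehyde 3 through a closed, zinc-centred six-membered (Zimmerman–Traxler-type) transition state and forms C1''–C2''. No ring is closed; the butenolide ring is kept as a template that holds C3'' and C9''. C7'' is set by the ligand (methyl delivered to the Re face of C4, giving 4R), and C2'' is set by the substrate, because the aldehyde approaches the enolate face anti to the new methyl group, giving the 3,4-trans lactone (3S). The carbinol carbon C1'' forms without control and needs none, since its oxygen is removed in step 4. The step needs 1,4- rather than 1,2-methyl transfer (secured by copper), aldol capture faster than opening of the enolate to a ketene (secured by having 3 present from the outset at low temperature and by chelation of zinc by its ortho alkoxy groups), and no direct methyl addition to the aldehyde (uncatalysed dimethylzinc adds only slowly to a hindered, electron-rich benzaldehyde).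

Step 4
Reactants: 7 (3S,4R)-3-{[2-(benzyloxy)-4,6-bis(methoxymethoxy)phenyl](hydroxy)methyl}-4-methyldihydrofuran-2(3H)-one
Product: 8 (3R,4R)-3-[2-hydroxy-4,6-bis(methoxymethoxy)benzyl]-4-methyldihydrofuran-2(3H)-one
Conditions: H2 (1 atm), Pd(OH)2/C, EtOAc–AcOH (5:1), rt
Reagents that add atoms: none
Why: Catalytic hydrogenolysis should cleave both benzylic C–O bonds: the benzyl ether (freeing the C8a phenol) and the carbinol C1''–OH, which is unusually labile on a 2,4,6-trioxygenated ring. No alkene is present yet, and the acetals and lactone are inert. C2'' and C7'' are not involved, and the trans lactone is also the thermodynamic isomer, so any erosion at C2'' could be corrected by base equilibration.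

Step 5
Reactants: 8 (3R,4R)-3-[2-hydroxy-4,6-bis(methoxymethoxy)benzyl]-4-methyldihydrofuran-2(3H)-one
Product: 9 (3R,4R)-3-[2-hydroxy-4,6-bis(methoxymethoxy)benzyl]-4-methyltetrahydrofuran-2-ol (anomers)
Conditions: i-Bu2AlH (2.3 equiv), CH2Cl2, −78 °C; aq. potassium sodium tartrate
Reagents that add atoms: none
Why: Partial reduction of a γ-lactone by i-Bu2AlH at low temperature stops at the aluminium lactolate. One equivalent of hydride is consumed by the phenol.

Step 6
Reactants: 9 (3R,4R)-3-[2-hydroxy-4,6-bis(methoxymethoxy)benzyl]-4-methyltetrahydrofuran-2-ol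
Product: 11 (4S,5R)-4-[2-hydroxy-4,6-bis(methoxymethoxy)benzyl]-5-methyltetrahydro-2H-pyran-2-ol (anomers), via enol ether 10 (not isolated)
Conditions: Ph3PCH2OMe Cl (4 equiv), KN(SiMe3)2 (3.9 equiv), THF, 0 °C → rt; crude 10 then 1 M aq. HCl–THF (1:4), dilute, rt
Reagents that add atoms: (methoxymethyl)triphenylphosphonium chloride, COC[P+](c1ccccc1)(c1ccccc1)c1ccccc1.[Cl-]; water, O
Why: Wittig methoxymethylenation of the open hydroxy-aldehyde form of the lactol gives enol ether 10. Its mild hydrolysis releases the one-carbon-homologous aldehyde C4'', which closes on C9''–OH as the six-membered lactol. C2'' is α to a carbonyl only in the open form of 9, and fast ylide addition should outrun enolisation.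

Step 7
Reactants: 11 (4S,5R)-4-[2-hydroxy-4,6-bis(methoxymethoxy)benzyl]-5-methyltetrahydro-2H-pyran-2-ol
Product: 12 (2R,3R)-3-[2-hydroxy-4,6-bis(methoxymethoxy)benzyl]-2,6-dimethylhept-5-en-1-ol
Conditions: i-PrPPh3 I (5 equiv), n-BuLi (4.8 equiv), THF, 0 °C; then 11, −78 °C → rt
Reagents that add atoms: isopropyltriphenylphosphonium iodide, CC(C)[P+](c1ccccc1)(c1ccccc1)c1ccccc1.[I-]
Why: Wittig olefination of a lactol with the non-stabilised isopropylidene ylide forms C4''=C5'' (no E/Z question, two identical methyl groups) and releases C9''–OH. The excess ylide covers the phenol and the lactol hydroxyl.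

Step 8
Reactants: 12 (2R,3R)-3-[2-hydroxy-4,6-bis(methoxymethoxy)benzyl]-2,6-dimethylhept-5-en-1-ol
Product: 14 2-hydroxy-3-{(2R)-2-[(2R)-1-hydroxypropan-2-yl]-5-methylhex-4-en-1-yl}-4,6-bis(methoxymethoxy)benzaldehyde, via hydroxymethylphenol 13 (not isolated)
Conditions: MgCl2 (3 equiv), Et3N (6 equiv), (CH2O)n (8 equiv), MeCN, reflux; sat. aq. NH4Cl
Reagents that add atoms: paraformaldehyde (formaldehyde), C=O
Why: Magnesium-mediated ortho-formylation (Casnati–Skattebøl): the magnesium phenoxide delivers formaldehyde only to the carbon ortho to the free phenol, giving 13, which a second formaldehyde oxidises by hydride transfer. The other ortho position is C8, so the formyl group can enter only at C4a, and this fixes the C8a oxygen as the future O1. Alkene, acetals and the free primary alcohol are tolerated by this weakly basic medium.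

Step 9
Reactants: 14 2-hydroxy-3-{(2R)-2-[(2R)-1-hydroxypropan-2-yl]-5-methylhex-4-en-1-yl}-4,6-bis(methoxymethoxy)benzaldehyde
Product: 15 1-(2-hydroxy-3-{(2R)-2-[(2R)-1-hydroxypropan-2-yl]-5-methylhex-4-en-1-yl}-4,6-bis(methoxymethoxy)phenyl)prop-2-yn-1-ol (carbinol epimers)
Conditions: HC≡CMgBr (4 equiv), THF, 0 °C → rt; sat. aq. NH4Cl; used crude
Reagents that add atoms: ethynylmagnesium bromide, C#C[Mg]Br
Why: Grignard addition of an acetylide to the aldehyde forms C4–C3. Two equivalents are consumed by the phenol and the primary alcohol. The new carbinol configuration is irrelevant because it is oxidised in step 10.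

Step 10
Reactants: 15 1-(2-hydroxy-3-{(2R)-2-[(2R)-1-hydroxypropan-2-yl]-5-methylhex-4-en-1-yl}-4,6-bis(methoxymethoxy)phenyl)prop-2-yn-1-ol
Product: 17 8-{(2R)-2-[(2R)-1-hydroxypropan-2-yl]-5-methylhex-4-en-1-yl}-5,7-bis(methoxymethoxy)-4H-chromen-4-one, via ynone 16 (not isolated)
Conditions: MnO2 (activated, 15 equiv), CH2Cl2, rt; filter; K2CO3 (0.2 equiv), acetone, rt
Reagents that add atoms: none
Why: MnO2 oxidises the benzylic–propargylic carbinol selectively (the primary aliphatic alcohol is not activated) to ynone 16. The ortho phenoxide then adds to the terminal alkyne carbon by 6-endo-dig oxa-Michael addition and closes ring C as the chromone. Only the C8a oxygen is free, so only the 8-alkyl isomer can form.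

Step 11
Reactants: 18 4-bromo-3-methoxyphenol
Product: 19 1-bromo-2-methoxy-4-(methoxymethoxy)benzene
Conditions: MOMCl (1.3 equiv), i-Pr2NEt (2 equiv), CH2Cl2, 0 °C → rt
Reagents that add atoms: chloromethyl methyl ether, COCCl
Why: O-alkylation of the phenol as the same acetal that protects ring A, so that all phenol protecting groups leave together in step 14.

Step 12
Reactants: 19 1-bromo-2-methoxy-4-(methoxymethoxy)benzene
Product: 22 [2-methoxy-4-(methoxymethoxy)phenyl]boronic acid, via aryllithium 20 (not isolated), via lithium borate 21 (not isolated)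
Conditions: n-BuLi (1.1 equiv), B(Oi-Pr)3 (1.5 equiv), THF–toluene, −78 °C; sat. aq. NH4Cl
Reagents that add atoms: triisopropyl borate, CC(C)OB(OC(C)C)OC(C)C; water, O
Why: Bromine–lithium exchange gives 20, which the borate captures as ate complex 21. Mild hydrolysis gives the boronic acid without touching the acetal.

Step 13
Reactants: 17 8-{(2R)-2-[(2R)-1-hydroxypropan-2-yl]-5-methylhex-4-en-1-yl}-5,7-bis(methoxymethoxy)-4H-chromen-4-one; 22 [2-methoxy-4-(methoxymethoxy)phenyl]boronic acid (3 equiv)
Product: 23 (2S)-8-{(2R)-2-[(2R)-1-hydroxypropan-2-yl]-5-methylhex-4-en-1-yl}-2-[2-methoxy-4-(methoxymethoxy)phenyl]-5,7-bis(methoxymethoxy)chroman-4-one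
Conditions: Pd(OCOCF3)2 (10 mol %), (R)-t-BuPyOX [(R)-4-tert-butyl-2-(pyridin-2-yl)-4,5-dihydrooxazole] (12 mol %), NH4PF6 (30 mol %), H2O (5 equiv), ClCH2CH2Cl, 55 °C
Reagents that add atoms: none
Why: Palladium-catalysed asymmetric conjugate addition of an arylboronic acid to a chromone: transmetalation gives a cationic aryl–divalent palladium species on the pyridine–oxazoline, which inserts C2=C3, and water protonates the palladium enolate. C2 is set under catalyst control (aryl delivered to the Re face of C2, giving 2S); the chain stereocentres are too remote to interfere. The base-free medium avoids retro-oxa-Michael opening of the product.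

Step 14
Reactants: 23 (2S)-8-{(2R)-2-[(2R)-1-hydroxypropan-2-yl]-5-methylhex-4-en-1-yl}-2-[2-methoxy-4-(methoxymethoxy)phenyl]-5,7-bis(methoxymethoxy)chroman-4-one
Product: 24 (2S)-5,7-dihydroxy-2-(4-hydroxy-2-methoxyphenyl)-8-{(2R)-2-[(2R)-1-hydroxypropan-2-yl]-5-methylhex-4-en-1-yl}chroman-4-one (CNP0081318.1)
Conditions: 3 M aq. HCl–MeOH (1:5), 45 °C, monitored; NaHCO3
Reagents that add atoms: none
Why: Acid-catalysed acetal methanolysis removes the three methoxymethyl groups. C2 of a flavanone is stable to acid, and the alkene has no hydroxyl placed for a five- or six-membered Markovnikov ether closure (C9''–OH could only form a seven-membered ring), so it should survive the short exposure.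

## Compound list

1 | 2,4,6-trihydroxybenzaldehyde | O=Cc1c(O)cc(O)cc1O | starting material
2 | 2-hydroxy-4,6-bis(methoxymethoxy)benzaldehyde | O=Cc1c(O)cc(OCOC)cc1OCOC | intermediate
3 | 2-(benzyloxy)-4,6-bis(methoxymethoxy)benzaldehyde | O=Cc1c(OCc2ccccc2)cc(OCOC)cc1OCOC | intermediate
4 | furan-2(5H)-one | O=C1OCC=C1 | starting material
5 | dimethylzinc | C[Zn]C | starting material
6 | methyl{[(4R)-4-methyl-4,5-dihydrofuran-2-yl]oxy}zinc (methylzinc enolate, not isolated) | C[Zn]OC1=C[C@@H](C)CO1 | intermediate
7 | (3S,4R)-3-{[2-(benzyloxy)-4,6-bis(methoxymethoxy)phenyl](hydroxy)methyl}-4-methyldihydrofuran-2(3H)-one (both carbinol epimers) | OC(c1c(OCc2ccccc2)cc(OCOC)cc1OCOC)[C@H]1C(=O)OC[C@@H]1C | intermediate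
8 | (3R,4R)-3-[2-hydroxy-4,6-bis(methoxymethoxy)benzyl]-4-methyldihydrofuran-2(3H)-one | Oc1cc(OCOC)cc(OCOC)c1C[C@H]1C(=O)OC[C@@H]1C | intermediate
9 | (3R,4R)-3-[2-hydroxy-4,6-bis(methoxymethoxy)benzyl]-4-methyltetrahydrofuran-2-ol (anomers) | Oc1cc(OCOC)cc(OCOC)c1C[C@H]1C(O)OC[C@@H]1C | intermediate
10 | (2R,3R)-3-[2-hydroxy-4,6-bis(methoxymethoxy)benzyl]-5-methoxy-2-methylpent-4-en-1-ol (E/Z mixture, not isolated) | COC=C[C@H](Cc1c(O)cc(OCOC)cc1OCOC)[C@@H](C)CO | intermediate
11 | (4S,5R)-4-[2-hydroxy-4,6-bis(methoxymethoxy)benzyl]-5-methyltetrahydro-2H-pyran-2-ol (anomers) | Oc1cc(OCOC)cc(OCOC)c1C[C@H]1CC(O)OC[C@@H]1C | intermediate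
12 | (2R,3R)-3-[2-hydroxy-4,6-bis(methoxymethoxy)benzyl]-2,6-dimethylhept-5-en-1-ol | Oc1cc(OCOC)cc(OCOC)c1C[C@@H](CC=C(C)C)[C@@H](C)CO | intermediate
13 | 2-(hydroxymethyl)-6-{(2R)-2-[(2R)-1-hydroxypropan-2-yl]-5-methylhex-4-en-1-yl}-3,5-bis(methoxymethoxy)phenol (not isolated) | OCc1c(O)c(C[C@@H](CC=C(C)C)[C@@H](C)CO)c(OCOC)cc1OCOC | intermediate
14 | 2-hydroxy-3-{(2R)-2-[(2R)-1-hydroxypropan-2-yl]-5-methylhex-4-en-1-yl}-4,6-bis(methoxymethoxy)benzaldehyde | O=Cc1c(O)c(C[C@@H](CC=C(C)C)[C@@H](C)CO)c(OCOC)cc1OCOC | intermediate
15 | 1-(2-hydroxy-3-{(2R)-2-[(2R)-1-hydroxypropan-2-yl]-5-methylhex-4-en-1-yl}-4,6-bis(methoxymethoxy)phenyl)prop-2-yn-1-ol (carbinol epimers) | C#CC(O)c1c(O)c(C[C@@H](CC=C(C)C)[C@@H](C)CO)c(OCOC)cc1OCOC | intermediate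
16 | 1-(2-hydroxy-3-{(2R)-2-[(2R)-1-hydroxypropan-2-yl]-5-methylhex-4-en-1-yl}-4,6-bis(methoxymethoxy)phenyl)prop-2-yn-1-one (not isolated) | C#CC(=O)c1c(O)c(C[C@@H](CC=C(C)C)[C@@H](C)CO)c(OCOC)cc1OCOC | intermediate
17 | 8-{(2R)-2-[(2R)-1-hydroxypropan-2-yl]-5-methylhex-4-en-1-yl}-5,7-bis(methoxymethoxy)-4H-chromen-4-one | O=c1ccoc2c(C[C@@H](CC=C(C)C)[C@@H](C)CO)c(OCOC)cc(OCOC)c12 | intermediate
18 | 4-bromo-3-methoxyphenol | COc1cc(O)ccc1Br | starting material
19 | 1-bromo-2-methoxy-4-(methoxymethoxy)benzene | COCOc1ccc(Br)c(OC)c1 | intermediate
20 | [2-methoxy-4-(methoxymethoxy)phenyl]lithium (not isolated) | [Li]c1ccc(OCOC)cc1OC | intermediate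
21 | lithium [2-methoxy-4-(methoxymethoxy)phenyl]triisopropoxyborate (not isolated) | CC(C)O[B-](OC(C)C)(OC(C)C)c1ccc(OCOC)cc1OC.[Li+] | intermediate
22 | [2-methoxy-4-(methoxymethoxy)phenyl]boronic acid | COCOc1ccc(B(O)O)c(OC)c1 | intermediate
23 | (2S)-8-{(2R)-2-[(2R)-1-hydroxypropan-2-yl]-5-methylhex-4-en-1-yl}-2-[2-methoxy-4-(methoxymethoxy)phenyl]-5,7-bis(methoxymethoxy)chroman-4-one | COc1cc(OCOC)ccc1[C@@H]1CC(=O)c2c(OCOC)cc(OCOC)c(C[C@@H](CC=C(C)C)[C@@H](C)CO)c2O1 | intermediate
24 | (2S)-5,7-dihydroxy-2-(4-hydroxy-2-methoxyphenyl)-8-{(2R)-2-[(2R)-1-hydroxypropan-2-yl]-5-methylhex-4-en-1-yl}chroman-4-one (CNP0081318.1) | COc1cc(O)ccc1[C@@H]1CC(=O)c2c(O)cc(O)c(C[C@@H](CC=C(C)C)[C@@H](C)CO)c2O1 | target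

## Step count and least certain steps

Total step count: 14. Longest linear sequence: 12 steps (steps 1 to 10, 13 and 14); steps 11 and 12 make boronic acid 22.

Step 3 (key step). The most likely failure is slow aldol capture by the hindered, electron-rich aldehyde, so that the zinc enolate opens to a ketene and oligomerises. The second is weak facial discrimination with the less reactive methylzinc reagent. The fallback separates the two bond formations. It sets out from 3 and returns at 7. 4-Methylfuran-2(5H)-one F1 is hydrogenated with Ru(OAc)2(BINAP) (divalent ruthenium, antipode chosen for the R product) to (R)-4-methyldihydrofuran-2(3H)-one F2. LiN(i-Pr)2 in THF at −78 °C gives its lithium enolate F3, and addition of 3 should give 7, the aldehyde again approaching anti to the methyl group.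

Step 4. The carbinol C–O bond may be cleaved incompletely, or C2'' may be lost if the carbinol ionises towards a quinone-methide-like species and a proton then leaves C2'' before reduction. The fallback replaces the ionic pathway by a radical one. It sets out from 7 and returns at 8. The carbinol is converted with PhOC(S)Cl, pyridine and DMAP into the O-phenyl thionocarbonate F4. Bu3SnH and AIBN in toluene at 80 °C (Barton–McCombie deoxygenation) give (3R,4R)-3-[2-(benzyloxy)-4,6-bis(methoxymethoxy)benzyl]-4-methyldihydrofuran-2(3H)-one F5. Neutral hydrogenolysis of the aryl benzyl ether (H2, Pd/C, EtOAc) then gives 8.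

Step 10. The propargylic carbinol may decompose by loss of water, and the terminal ynone may polymerise or close in the 5-exo sense before the 6-endo closure. The fallback builds the chromone from a methyl ketone. It sets out from 14 and returns at 17. MeMgBr gives the 1-arylethanol F6, and MnO2 gives the chelated acetophenone F7. Me2NCH(OMe)2 at 90 °C gives the enaminone F8, which should cyclise on silica gel or with dilute acid, with loss of dimethylamine, to 17.

Step 13. Protodeboronation of the electron-rich, ortho-substituted boronic acid may outrun insertion into the deactivated chromone, and the ortho-methoxy group may lower the facial selectivity. The fallback forms O1–C2 instead of C2–C1', at the price of stereocontrol at C2. It sets out from 14 (through F7 as above) and returns at 23. Aryllithium 20 is formylated with DMF to 2-methoxy-4-(methoxymethoxy)benzaldehyde F9. Claisen–Schmidt condensation of F7 with F9 (KOH, EtOH) gives the 2'-hydroxychalcone F10. NaOAc in refluxing EtOH closes it by oxa-Michael addition, only onto the free C8a oxygen, to 23 and its (2R)-epimer F11. These would be separated on a chiral stationary phase, and F11 re-equilibrated through F10 and recycled.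

## Further compounds

F1 | step 3 | 4-methylfuran-2(5H)-one | CC1=CC(=O)OC1
F2 | step 3 | (R)-4-methyldihydrofuran-2(3H)-one | O=C1C[C@@H](C)CO1
F3 | step 3 | lithium enolate of (R)-4-methyldihydrofuran-2(3H)-one | [Li]OC1=C[C@@H](C)CO1
F4 | step 4 | O-{[2-(benzyloxy)-4,6-bis(methoxymethoxy)phenyl][(3S,4R)-4-methyl-2-oxotetrahydrofuran-3-yl]methyl} O-phenyl carbonothioate | S=C(Oc1ccccc1)OC(c1c(OCc2ccccc2)cc(OCOC)cc1OCOC)[C@H]1C(=O)OC[C@@H]1C
F5 | step 4 | (3R,4R)-3-[2-(benzyloxy)-4,6-bis(methoxymethoxy)benzyl]-4-methyldihydrofuran-2(3H)-one | C(Oc1cc(OCOC)cc(OCOC)c1C[C@H]1C(=O)OC[C@@H]1C)c1ccccc1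
F6 | step 10 | 1-(2-hydroxy-3-{(2R)-2-[(2R)-1-hydroxypropan-2-yl]-5-methylhex-4-en-1-yl}-4,6-bis(methoxymethoxy)phenyl)ethan-1-ol | CC(O)c1c(O)c(C[C@@H](CC=C(C)C)[C@@H](C)CO)c(OCOC)cc1OCOC
F7 | step 10 | 1-(2-hydroxy-3-{(2R)-2-[(2R)-1-hydroxypropan-2-yl]-5-methylhex-4-en-1-yl}-4,6-bis(methoxymethoxy)phenyl)ethan-1-one | CC(=O)c1c(O)c(C[C@@H](CC=C(C)C)[C@@H](C)CO)c(OCOC)cc1OCOC
F8 | step 10 | (E)-3-(dimethylamino)-1-(2-hydroxy-3-{(2R)-2-[(2R)-1-hydroxypropan-2-yl]-5-methylhex-4-en-1-yl}-4,6-bis(methoxymethoxy)phenyl)prop-2-en-1-one | CN(C)/C=C/C(=O)c1c(O)c(C[C@@H](CC=C(C)C)[C@@H](C)CO)c(OCOC)cc1OCOC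
F9 | step 13 | 2-methoxy-4-(methoxymethoxy)benzaldehyde | COCOc1ccc(C=O)c(OC)c1
F10 | step 13 | (E)-1-(2-hydroxy-3-{(2R)-2-[(2R)-1-hydroxypropan-2-yl]-5-methylhex-4-en-1-yl}-4,6-bis(methoxymethoxy)phenyl)-3-[2-methoxy-4-(methoxymethoxy)phenyl]prop-2-en-1-one | COc1cc(OCOC)ccc1/C=C/C(=O)c1c(O)c(C[C@@H](CC=C(C)C)[C@@H](C)CO)c(OCOC)cc1OCOC
F11 | step 13 | (2R)-8-{(2R)-2-[(2R)-1-hydroxypropan-2-yl]-5-methylhex-4-en-1-yl}-2-[2-methoxy-4-(methoxymethoxy)phenyl]-5,7-bis(methoxymethoxy)chroman-4-one | COc1cc(OCOC)ccc1[C@H]1CC(=O)c2c(OCOC)cc(OCOC)c(C[C@@H](CC=C(C)C)[C@@H](C)CO)c2O1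
A1 | alternative 1 | 2-{(2R)-2-[(2R)-1-(tert-butyldimethylsilyloxy)propan-2-yl]-5-methylhex-4-en-1-yl}-5-ethoxy-3-(triisopropylsilyloxy)phenol | Oc1cc(OCC)cc(O[Si](C(C)C)(C(C)C)C(C)C)c1C[C@@H](CC=C(C)C)[C@@H](C)CO[Si](C)(C)C(C)(C)C
A2 | alternative 1 | 3-ethoxycyclobut-2-en-1-one | CCOC1=CC(=O)C1
A3 | alternative 1 | tert-butyldimethyl{[(2R,3R)-2,6-dimethyl-3-[3-(triisopropylsilyloxy)prop-2-yn-1-yl]hept-5-en-1-yl]oxy}silane | CC(C)[Si](OC#CC[C@@H](CC=C(C)C)[C@@H](C)CO[Si](C)(C)C(C)(C)C)(C(C)C)C(C)C
A4 | alternative 2 | (2S,4S)-8-{(2R)-2-[(2R)-1-(tert-butyldimethylsilyloxy)propan-2-yl]-5-methylhex-4-en-1-yl}-2-[2-methoxy-4-(methoxymethoxy)phenyl]-5,7-bis(methoxymethoxy)chroman-4-ol | COc1cc(OCOC)ccc1[C@@H]1C[C@H](O)c2c(OCOC)cc(OCOC)c(C[C@@H](CC=C(C)C)[C@@H](C)CO[Si](C)(C)C(C)(C)C)c2O1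
A5 | alternative 2 | (1S,3S)-1-(2-bromo-3-{(2R)-2-[(2R)-1-(tert-butyldimethylsilyloxy)propan-2-yl]-5-methylhex-4-en-1-yl}-4,6-bis(methoxymethoxy)phenyl)-3-[2-methoxy-4-(methoxymethoxy)phenyl]propane-1,3-diol | COc1cc(OCOC)ccc1[C@@H](O)C[C@H](O)c1c(OCOC)cc(OCOC)c(C[C@@H](CC=C(C)C)[C@@H](C)CO[Si](C)(C)C(C)(C)C)c1Br
A6 | alternative 3 | (2S)-8-{(2R)-2-[(2R)-1-(tert-butyldimethylsilyloxy)propan-2-yl]-5-methylhex-4-en-1-yl}-2-[2-methoxy-4-(triisopropylsilyloxy)phenyl]-5,7-bis(triisopropylsilyloxy)chroman-4-one | COc1cc(O[Si](C(C)C)(C(C)C)C(C)C)ccc1[C@@H]1CC(=O)c2c(O[Si](C(C)C)(C(C)C)C(C)C)cc(O[Si](C(C)C)(C(C)C)C(C)C)c(C[C@@H](CC=C(C)C)[C@@H](C)CO[Si](C)(C)C(C)(C)C)c2O1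
A7 | alternative 3 | 2-diazo-1-(3-{(2R)-2-[(2R)-1-(tert-butyldimethylsilyloxy)propan-2-yl]-5-methylhex-4-en-1-yl}-2-{[2-methoxy-4-(triisopropylsilyloxy)benzyl]oxy}-4,6-bis(triisopropylsilyloxy)phenyl)ethan-1-one | COc1cc(O[Si](C(C)C)(C(C)C)C(C)C)ccc1COc1c(C(=O)C=[N+]=[N-])c(O[Si](C(C)C)(C(C)C)C(C)C)cc(O[Si](C(C)C)(C(C)C)C(C)C)c1C[C@@H](CC=C(C)C)[C@@H](C)CO[Si](C)(C)C(C)(C)C
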